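**Retrosynthetic overview** (flavanone numbering: O1, C2–C8a for rings C/A, C1′–C6′ for ring B)
1. The target is a (2S)-flavanone, 6,2′-diprenylhesperetin. The last operation removes a single MOM group from O7.
2. The key disconnection is C2–C1′. Ring C goes back to the chromone level and ring B to an arylboronic acid, and a Rh(I)/chiral bisphosphine 1,4-addition makes the bond and sets C2.
3. In the same stroke both prenyl groups go back from C6 (ring A) and C2′ (ring B) to O5 and O3′ as 1,1-dimethylallyl ethers. These O–C bonds are temporary and return the prenyl groups by two aromatic Claisen shifts when the coupling flask is heated.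
4. Enabling feature: C2 is the β-carbon of the planar vinylogous ester O1–C2=C3–C4=O of ring C. Each prenylated carbon is also the only free ortho position of a phenolic oxygen (O5: C6 free, C4a is the ring fusion; O3′: C2′ free, C4′ carries OMe). The O→C transfer is therefore regiospecific, and C2′ is still unsubstituted when C1′ is coupled.
5. Ring order: rings A and B are bought aromatic. Ring C is closed once, as the pyranone, by the enaminone route, and the key step brings it to the chromanone level.

Key step: step 8

Assumption: the sense of induction is taken from the cyclic-enone model for (S)-configured biaryl bisphosphines, which gives (S) at the β-carbon. If the coupling favours the other face, the (R)-ligand is used and nothing else changes.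

**Step 1**
Reactants: 1 2,4,6-trihydroxyacetophenone
Product: 2 1-[2,6-dihydroxy-4-(methoxymethoxy)phenyl]ethan-1-one
Conditions: MOMCl (1.05 equiv), i-Pr2NEt (1.2 equiv), THF, 0 °C
Reagents that add atoms: chloromethyl methyl ether (MOMCl), COCCl
Why: Williamson-type O-alkylation, in which the 4-OH is the most acidic hydroxyl and the only one not held in a hydrogen bond to the acetyl C=O, so one equivalent of MOMCl should react there first.

**Step 2**
Reactants: 2 1-[2,6-dihydroxy-4-(methoxymethoxy)phenyl]ethan-1-one; 3 3-chloro-3-methylbut-1-yne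
Product: 4 1-{2-hydroxy-4-(methoxymethoxy)-6-[(2-methylbut-3-yn-2-yl)oxy]phenyl}ethan-1-one
Conditions: 3 (1.2 equiv), DBU (1.3 equiv), CuCl2·2H2O (1 mol %), MeCN, 0 °C to rt
Reagents that add atoms: none
Why: Copper-catalysed propargylic etherification (the phenoxide attacks a copper allenylidene at its tertiary carbon), in which the two hydroxyls of 2 are equivalent and the one left after the first etherification is locked in the hydrogen bond to C=O, which should stop the reaction at the monoether.

**Step 3**
Reactants: 4 1-{2-hydroxy-4-(methoxymethoxy)-6-[(2-methylbut-3-yn-2-yl)oxy]phenyl}ethan-1-one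
Product: 6 7-(methoxymethoxy)-5-[(2-methylbut-3-yn-2-yl)oxy]-4H-chromen-4-one, via enaminone 5 (not isolated)
Conditions: DMF-DMA (3 equiv), toluene, 85 °C; evaporate; AcOH, 60 °C
Reagents that add atoms: N,N-dimethylformamide dimethyl acetal (DMF-DMA), COC(OC)N(C)C
Why: Enaminone route to chromones, in which the acetyl CH3 condenses with DMF-DMA to the β-dimethylamino enone 5 and in warm acetic acid the free ortho-OH adds to its β-carbon with loss of dimethylamine (6-endo addition–elimination), conditions that the MOM acetal and the acid-tolerant propargylic ether should survive.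

**Step 4**
Reactants: 6 7-(methoxymethoxy)-5-[(2-methylbut-3-yn-2-yl)oxy]-4H-chromen-4-one
Product: 7 7-(methoxymethoxy)-5-[(2-methylbut-3-en-2-yl)oxy]-4H-chromen-4-one
Conditions: H2 (1 atm), Lindlar catalyst, quinoline, EtOAc, rt
Reagents that add atoms: none
Why: Lindlar semihydrogenation, in which the poisoned Pd surface should take the terminal alkyne to the vinyl group and leave the pyranone C2=C3 bond, the MOM group and the aryl ether untouched.

**Step 5**
Reactants: 8 5-bromo-2-methoxyphenol; 3 3-chloro-3-methylbut-1-yne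
Product: 9 4-bromo-1-methoxy-2-[(2-methylbut-3-yn-2-yl)oxy]benzene
Conditions: 3 (1.2 equiv), DBU (1.3 equiv), CuCl2·2H2O (1 mol %), MeCN, 0 °C
Reagents that add atoms: none
Why: Copper-catalysed propargylic etherification as in step 2, with the single phenolic OH as the only nucleophile and the aryl bromide inert under these conditions.

**Step 6**
Reactants: 9 4-bromo-1-methoxy-2-[(2-methylbut-3-yn-2-yl)oxy]benzene
Product: 10 4-bromo-1-methoxy-2-[(2-methylbut-3-en-2-yl)oxy]benzene
Conditions: H2 (1 atm), Lindlar catalyst, quinoline, EtOAc, rt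
Reagents that add atoms: none
Why: Lindlar semihydrogenation of the terminal alkyne, during which the aryl bromide should not be hydrogenolysed over the poisoned catalyst.

**Step 7**
Reactants: 10 4-bromo-1-methoxy-2-[(2-methylbut-3-en-2-yl)oxy]benzene
Product: 13 {4-methoxy-3-[(2-methylbut-3-en-2-yl)oxy]phenyl}boronic acid, via aryllithium 11 (not isolated), via lithium aryl(triisopropoxy)borate 12 (not isolated)
Conditions: B(Oi-Pr)3 (1.5 equiv), n-BuLi (1.15 equiv), THF/toluene, −78 °C (borate present from the start); sat. aq NH4Cl, 0 °C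
Reagents that add atoms: triisopropyl borate, CC(C)OB(OC(C)C)OC(C)C; water, O
Why: Bromine–lithium exchange and borylation, in which the ether has no hydrogen on its O-bearing carbon so that no Wittig rearrangement is open to it, and the near-neutral NH4Cl hydrolysis spares the acid-labile tertiary allyl ether.

**Step 8**
Reactants: 7 7-(methoxymethoxy)-5-[(2-methylbut-3-en-2-yl)oxy]-4H-chromen-4-one; 13 {4-methoxy-3-[(2-methylbut-3-en-2-yl)oxy]phenyl}boronic acid
Product: 15 (2S)-5-hydroxy-2-[3-hydroxy-4-methoxy-2-(3-methylbut-2-en-1-yl)phenyl]-7-(methoxymethoxy)-6-(3-methylbut-2-en-1-yl)-2,3-dihydro-4H-chromen-4-one, via bis(1,1-dimethylallyl) ether flavanone 14 (not isolated)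
Conditions: 13 (1.2 equiv), [RhCl(C2H4)2]2 (2.5 mol %), (S)-MeO-F12-BIPHEP (5.5 mol %), aq KOH (10 mol %), toluene/H2O 10:1, Ar, 30 °C; then the same flask, sealed, 115 °C
Reagents that add atoms: none
Why: Hayashi–Miyaura asymmetric 1,4-addition followed in the same flask by two aromatic Claisen rearrangements: B-to-Rh transmetalation of 13 gives an aryl–Rh(I) species, the C2=C3 bond of chromone 7 inserts into it (C1′–C2 formed) and water protonates the oxa-π-allyl rhodium enolate to release 14 and Rh–OH, a reaction type known for chromones including 5,7-dioxygenated ones. The only new stereocentre, C2, is controlled by the (S)-biaryl bisphosphine, whose quadrant blocking lets the flat s-trans enone bind through one face only, the face that leads to (S) by the model for cyclic enones. No ring is closed; ring C merely passes from the pyranone to the dihydropyranone level. At 115 °C each ArO–C(CH3)2–CH=CH2 unit of 14 undergoes a suprafacial chair-like [3,3] shift with allyl inversion and the dienones tautomerise, so that CH2-bound prenyl groups appear at C6 and C2′ while O5–H and O3′–H are set free, the geminal methyl groups lowering the barrier far below that of simple allyl aryl ethers. Regioselectivity is secured by the substrate, since the second ortho position of O5 is the ring-fusion carbon C4a and that of O3′ is the methoxy-bearing C4′, and chemoselectivity in the coupling is secured by the absence of an ortho substituent next to boron, by the quaternary O-bearing carbon that excludes isomerisation to enol ethers, and by the flanked, electron-rich C4=O that resists 1,2-addition. The boric acid formed keeps the medium close to neutral, which should hold back retro-oxa-Michael opening of ring C and so preserve C2.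

**Step 9**
Reactants: 15 (2S)-5-hydroxy-2-[3-hydroxy-4-methoxy-2-(3-methylbut-2-en-1-yl)phenyl]-7-(methoxymethoxy)-6-(3-methylbut-2-en-1-yl)-2,3-dihydro-4H-chromen-4-one
Product: 16 (2S)-5,7-dihydroxy-2-[3-hydroxy-4-methoxy-2-(3-methylbut-2-en-1-yl)phenyl]-6-(3-methylbut-2-en-1-yl)-2,3-dihydro-4H-chromen-4-one
Conditions: 3 M aq HCl (cat.), MeOH, 45 °C
Reagents that add atoms: none
Why: Acid-catalysed acetal cleavage (transacetalisation to methanol), a standard unmasking for prenylated flavonoids in which the aryl MOM acetal should ionise faster than the trisubstituted alkenes are protonated, and which creates no base that could open ring C and scramble C2.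

**Compound list**
1 | 2,4,6-trihydroxyacetophenone | CC(=O)c1c(O)cc(O)cc1O | starting material
2 | 1-[2,6-dihydroxy-4-(methoxymethoxy)phenyl]ethan-1-one | CC(=O)c1c(O)cc(OCOC)cc1O | intermediate
3 | 3-chloro-3-methylbut-1-yne | C#CC(C)(C)Cl | starting material
4 | 1-{2-hydroxy-4-(methoxymethoxy)-6-[(2-methylbut-3-yn-2-yl)oxy]phenyl}ethan-1-one | CC(=O)c1c(O)cc(OCOC)cc1OC(C)(C)C#C | intermediate
5 | (E)-3-(dimethylamino)-1-{2-hydroxy-4-(methoxymethoxy)-6-[(2-methylbut-3-yn-2-yl)oxy]phenyl}prop-2-en-1-one | CN(C)/C=C/C(=O)c1c(O)cc(OCOC)cc1OC(C)(C)C#C | intermediate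
6 | 7-(methoxymethoxy)-5-[(2-methylbut-3-yn-2-yl)oxy]-4H-chromen-4-one | O=c1ccoc2cc(OCOC)cc(OC(C)(C)C#C)c12 | intermediate
7 | 7-(methoxymethoxy)-5-[(2-methylbut-3-en-2-yl)oxy]-4H-chromen-4-one | O=c1ccoc2cc(OCOC)cc(OC(C)(C)C=C)c12 | intermediate
8 | 5-bromo-2-methoxyphenol | COc1ccc(Br)cc1O | starting material
9 | 4-bromo-1-methoxy-2-[(2-methylbut-3-yn-2-yl)oxy]benzene | COc1ccc(Br)cc1OC(C)(C)C#C | intermediate
10 | 4-bromo-1-methoxy-2-[(2-methylbut-3-en-2-yl)oxy]benzene | COc1ccc(Br)cc1OC(C)(C)C=C | intermediate
11 | {4-methoxy-3-[(2-methylbut-3-en-2-yl)oxy]phenyl}lithium | COc1ccc([Li])cc1OC(C)(C)C=C | intermediate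
12 | lithium {4-methoxy-3-[(2-methylbut-3-en-2-yl)oxy]phenyl}tri(propan-2-yloxy)borate | [Li+].COc1ccc([B-](OC(C)C)(OC(C)C)OC(C)C)cc1OC(C)(C)C=C | intermediate
13 | {4-methoxy-3-[(2-methylbut-3-en-2-yl)oxy]phenyl}boronic acid | COc1ccc(B(O)O)cc1OC(C)(C)C=C | intermediate
14 | (2S)-7-(methoxymethoxy)-2-{4-methoxy-3-[(2-methylbut-3-en-2-yl)oxy]phenyl}-5-[(2-methylbut-3-en-2-yl)oxy]-2,3-dihydro-4H-chromen-4-one | COc1ccc([C@@H]2CC(=O)c3c(cc(OCOC)cc3OC(C)(C)C=C)O2)cc1OC(C)(C)C=C | intermediate
15 | (2S)-5-hydroxy-2-[3-hydroxy-4-methoxy-2-(3-methylbut-2-en-1-yl)phenyl]-7-(methoxymethoxy)-6-(3-methylbut-2-en-1-yl)-2,3-dihydro-4H-chromen-4-one | COc1ccc([C@@H]2CC(=O)c3c(cc(OCOC)c(CC=C(C)C)c3O)O2)c(CC=C(C)C)c1O | intermediate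
16 | (2S)-5,7-dihydroxy-2-[3-hydroxy-4-methoxy-2-(3-methylbut-2-en-1-yl)phenyl]-6-(3-methylbut-2-en-1-yl)-2,3-dihydro-4H-chromen-4-one | COc1ccc([C@@H]2CC(=O)c3c(cc(O)c(CC=C(C)C)c3O)O2)c(CC=C(C)C)c1O | target

**Totals:** the route has 9 steps, and the longest linear sequence is 6 steps (1, 2, 3, 4, 8, 9).

**Steps most likely to fail**

**Step 8 (key step).**
- Insertion into the electron-rich 5,7-dialkoxychromone may be slower than protodeboronation.
- Aryl-rhodium may add to the vinyl groups with β-oxygen elimination, or the tertiary allyl ethers may ionise.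
- Ring C may open and reclose (retro-oxa-Michael) during the heating phase and erode the configuration at C2.
- On ring B the allyl unit may travel on to the para position instead of resting at the crowded C2′.

The fallback moves the O→C transfer in front of the coupling, where nothing stereogenic is at stake, and sets out from 7 and 10. Heating 7 alone in toluene at 110 °C should give 5-hydroxy-7-(methoxymethoxy)-6-prenylchromone F1. Heating 10 alone should give 3-bromo-6-methoxy-2-prenylphenol F2. F2 is capped with MOMCl/i-Pr2NEt to the MOM ether F3. This ether now tolerates Pd(0) and is converted by Miyaura borylation (B2pin2, Pd(dppf)Cl2, KOAc, dioxane, 80 °C) into the pinacol boronate F4. A Rh(I)/chiral diene 1,4-addition of F4 to F1 follows, a catalyst class that accepts ortho-substituted arylboron reagents, and should give the bis-MOM flavanone F5. HCl/MeOH as in step 9 then removes both MOM groups, and the fallback comes back to the route at 16.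

**Step 2.**
- O-alkylation of the chelated phenoxide by a tertiary electrophile may be sluggish.
- Both hydroxyls may be etherified.
- The electron-rich ring may be alkylated at carbon.

The fallback uses a primary allyl group as carrier and finishes the prenyl group by metathesis. It sets out from 2. Allyl bromide/K2CO3 in acetone should give the monoallyl ether F6. DMF-DMA and then AcOH, as in step 3, lead through the enaminone F7 to 5-(allyloxy)-7-(methoxymethoxy)chromone F8. An aromatic Claisen rearrangement at the achiral chromone stage (N,N-diethylaniline, 190 °C, C6 again the only free ortho position) should give 6-allyl-5-hydroxy-7-(methoxymethoxy)chromone F9. Cross-metathesis with 2-methylbut-2-ene (Grubbs second-generation catalyst, CH2Cl2, 40 °C) converts this into the 6-prenylchromone F1 already described for step 8. Coupling of F1 with 13 under the conditions of step 8 gives the mono(1,1-dimethylallyl) ether flavanone F10. Only its ring-B ether has to migrate on heating, and the fallback comes back to the route at 15.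

**Step 9.**
- Acid may add the O5, O7 or O3′ hydroxyl to a neighbouring prenyl double bond (chroman formation).
- Acid may promote enolisation and opening of ring C, with loss of configurational purity.

The fallback lets no acid act after the prenyl groups and C2 exist, and sets out from 6. HCl/MeOH at the acid-tolerant propargyl ether stage should give 7-hydroxy-5-[(2-methylbut-3-yn-2-yl)oxy]chromone F11. Lindlar semihydrogenation gives 7-hydroxy-5-[(2-methylbut-3-en-2-yl)oxy]chromone F12. Base-free coupling with 13 (preformed hydroxo-rhodium/(S)-bisphosphine complex, dioxane/H2O, 35 °C) gives the 7-hydroxy bis-ether flavanone F13. Heating this in the same flask to 115 °C makes both allyl units migrate, and the fallback comes back to the route at 16.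

**Further compounds**
F1 | step 8 | 5-hydroxy-7-(methoxymethoxy)-6-(3-methylbut-2-en-1-yl)-4H-chromen-4-one | O=c1ccoc2cc(OCOC)c(CC=C(C)C)c(O)c12
F2 | step 8 | 3-bromo-6-methoxy-2-(3-methylbut-2-en-1-yl)phenol | COc1ccc(Br)c(CC=C(C)C)c1O
F3 | step 8 | 1-bromo-4-methoxy-3-(methoxymethoxy)-2-(3-methylbut-2-en-1-yl)benzene | COc1ccc(Br)c(CC=C(C)C)c1OCOC
F4 | step 8 | 2-[4-methoxy-3-(methoxymethoxy)-2-(3-methylbut-2-en-1-yl)phenyl]-4,4,5,5-tetramethyl-1,3,2-dioxaborolane | COc1ccc(B2OC(C)(C)C(C)(C)O2)c(CC=C(C)C)c1OCOC
F5 | step 8 | (2S)-5-hydroxy-7-(methoxymethoxy)-2-[4-methoxy-3-(methoxymethoxy)-2-(3-methylbut-2-en-1-yl)phenyl]-6-(3-methylbut-2-en-1-yl)-2,3-dihydro-4H-chromen-4-one | COc1ccc([C@@H]2CC(=O)c3c(cc(OCOC)c(CC=C(C)C)c3O)O2)c(CC=C(C)C)c1OCOC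
F6 | step 2 | 1-[2-hydroxy-4-(methoxymethoxy)-6-(prop-2-en-1-yloxy)phenyl]ethan-1-one | CC(=O)c1c(O)cc(OCOC)cc1OCC=C
F7 | step 2 | (E)-3-(dimethylamino)-1-[2-hydroxy-4-(methoxymethoxy)-6-(prop-2-en-1-yloxy)phenyl]prop-2-en-1-one | CN(C)/C=C/C(=O)c1c(O)cc(OCOC)cc1OCC=C
F8 | step 2 | 7-(methoxymethoxy)-5-(prop-2-en-1-yloxy)-4H-chromen-4-one | O=c1ccoc2cc(OCOC)cc(OCC=C)c12
F9 | step 2 | 5-hydroxy-7-(methoxymethoxy)-6-(prop-2-en-1-yl)-4H-chromen-4-one | O=c1ccoc2cc(OCOC)c(CC=C)c(O)c12
F10 | step 2 | (2S)-5-hydroxy-7-(methoxymethoxy)-2-{4-methoxy-3-[(2-methylbut-3-en-2-yl)oxy]phenyl}-6-(3-methylbut-2-en-1-yl)-2,3-dihydro-4H-chromen-4-one | COc1ccc([C@@H]2CC(=O)c3c(cc(OCOC)c(CC=C(C)C)c3O)O2)cc1OC(C)(C)C=C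
F11 | step 9 | 7-hydroxy-5-[(2-methylbut-3-yn-2-yl)oxy]-4H-chromen-4-one | O=c1ccoc2cc(O)cc(OC(C)(C)C#C)c12
F12 | step 9 | 7-hydroxy-5-[(2-methylbut-3-en-2-yl)oxy]-4H-chromen-4-one | O=c1ccoc2cc(O)cc(OC(C)(C)C=C)c12
F13 | step 9 | (2S)-7-hydroxy-2-{4-methoxy-3-[(2-methylbut-3-en-2-yl)oxy]phenyl}-5-[(2-methylbut-3-en-2-yl)oxy]-2,3-dihydro-4H-chromen-4-one | COc1ccc([C@@H]2CC(=O)c3c(cc(O)cc3OC(C)(C)C=C)O2)cc1OC(C)(C)C=C
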